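**Retrosynthetic overview**
- Remove five MOM groups and oxidise one carbinol. Both 2,4-dioxygenated aryl ketones then come from one aryllithium added at once to a C3 aldehyde and a C5 cinnamoyl Weinreb amide.
- The C3 aldehyde comes from ozonolysis of an E-propenyl group. The C5 side chain comes from a Heck reaction on a 5-bromide.
- The dihydrofuran is the only ring formed, since all benzene rings are bought. It closes through the C2–O bond when an ortho-substituted phenol attacks a p-alkoxybenzylic cation, trans to the C3 substituent.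
- The C3–C3a bond and the C3 stereocentre come from an aromatic Claisen rearrangement of a Z-allyl aryl ether, with 1,3-chirality transfer from its C–O stereocentre.
- That ether comes from (R)-but-3-yn-2-ol by Mitsunobu inversion with 4-bromophenol, acetylide addition to an aryl aldehyde, and semi-hydrogenation.

Assumption: every compound marked as starting material in the list is taken to be a catalogue chemical.

**Step 1**
Reactants: 1 (R)-but-3-yn-2-ol; 2 4-bromophenol
Product: 3 1-bromo-4-{[(2S)-but-3-yn-2-yl]oxy}benzene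
Conditions: PPh3, DIAD, THF, 0 °C → rt
Reagents that add atoms: none
Why: Mitsunobu etherification, in which the acidic phenol displaces the activated secondary propargylic alcohol by SN2 with clean inversion, so the bought (R)-carbinol becomes the (S)-aryl ether.

**Step 2**
Reactants: 3 1-bromo-4-{[(2S)-but-3-yn-2-yl]oxy}benzene; 4 4-(methoxymethoxy)benzaldehyde
Product: 7 tert-butyldimethylsilyl ether of (4S)-4-(4-bromophenoxy)-1-[4-(methoxymethoxy)phenyl]pent-2-yn-1-ol (C1 epimers about 1:1), via lithium acetylide 5 (not isolated), via lithium alkoxide 6 (not isolated)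
Conditions: LiN(i-Pr)2 (LDA), THF, −78 °C; 4; then TBSOTf, −78 → 0 °C
Reagents that add atoms: tert-butyldimethylsilyl trifluoromethanesulfonate (TBSOTf), CC(C)(C)[Si](C)(C)OS(=O)(=O)C(F)(F)F
Why: Acetylide 1,2-addition to an aldehyde with in-flask O-silylation, in which the amide base removes only the alkyne C–H (no Br/Li exchange), C4 is untouched, and the new carbinol carbon may stay a mixture because it is ionised in step 4.

**Step 3**
Reactants: 7 silyl ether alkyne
Product: 8 tert-butyldimethylsilyl ether of (2Z,4S)-4-(4-bromophenoxy)-1-[4-(methoxymethoxy)phenyl]pent-2-en-1-ol (C1 epimers)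
Conditions: H2 (1 atm), Pd/CaCO3 poisoned with Pb(OAc)2 (Lindlar type), quinoline, EtOAc, rt
Reagents that add atoms: none
Why: Lindlar semi-hydrogenation delivers H2 syn on poisoned palladium and stops at the Z-alkene, leaving the aryl bromide, the benzylic and allylic C–O bonds and C4 unchanged.

**Step 4**
Reactants: 8 Z-allyl aryl ether
Product: 11 (2S,3S)-5-bromo-2-[4-(methoxymethoxy)phenyl]-3-[(1E)-prop-1-en-1-yl]-2,3-dihydro-1-benzofuran (trans), via ortho-dienone 9 (not isolated), via phenol 10 (not isolated)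
Conditions: Eu(fod)3 (10 mol %), PhMe, 110 °C, sealed tube; cool to 0 °C, then TsOH·H2O (20 mol %), MeCN co-solvent, 0 °C → rt
Reagents that add atoms: none
Why: Aromatic Claisen rearrangement ([3,3]-sigmatropic) forms C3–C3a suprafacially across the Z-allyl unit while allylic 1,3-strain keeps the methyl group outside, so the (S) C–O centre is relayed to the (S) benzylic carbon with an E-propenyl group, and after rearomatisation the acid ionises both silyl ether epimers to one p-alkoxybenzylic cation that the phenol traps anti to the propenyl group, setting C2 as (S), trans.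

**Step 5**
Reactants: 11 5-bromo-dihydrobenzofuran; 12 N-methoxy-N-methylprop-2-enamide
Product: 13 (2E)-N-methoxy-3-{(2S,3S)-2-[4-(methoxymethoxy)phenyl]-3-[(1E)-prop-1-en-1-yl]-2,3-dihydro-1-benzofuran-5-yl}-N-methylprop-2-enamide
Conditions: Pd(OAc)2 (5 mol %), P(o-tol)3 (12 mol %), NaOAc, DMA, 110 °C
Reagents that add atoms: none
Why: Mizoroki–Heck reaction, in which zerovalent palladium inserts into C5–Br and adds to the terminal electron-poor alkene far faster than to the hindered internal propenyl group, and syn insertion then syn β-hydride elimination gives the E-cinnamamide without touching C2 or C3.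

**Step 6**
Reactants: 13 Heck product
Product: 15 (2E)-3-{(2S,3S)-3-formyl-2-[4-(methoxymethoxy)phenyl]-2,3-dihydro-1-benzofuran-5-yl}-N-methoxy-N-methylprop-2-enamide, via secondary ozonide 14 (not isolated)
Conditions: O3, CH2Cl2, −78 °C (Sudan Red 7B end point); Me2S, −78 °C → rt; used crude
Reagents that add atoms: ozone, [O-][O+]=O
Why: Chemoselective ozonolysis (Criegee mechanism), in which electrophilic ozone takes the non-conjugated propenyl alkene well before the carbonyl-conjugated one, the dye marks the end point, and neutral reduction frees the aldehyde without epimerising C3.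

**Step 7**
Reactants: 16 4-bromobenzene-1,3-diol
Product: 17 1-bromo-2,4-bis(methoxymethoxy)benzene
Conditions: NaH, MOMCl, DMF, 0 °C → rt
Reagents that add atoms: chloromethyl methyl ether (MOMCl), COCCl
Why: Williamson-type O-alkylation of both phenoxides gives base-stable acetal ethers that tolerate and chelate the later aryllithium.

**Step 8**
Reactants: 15 aldehyde Weinreb amide; 17 1-bromo-2,4-bis(methoxymethoxy)benzene (2.4 equiv)
Product: 20 (2E)-1-[2,4-bis(methoxymethoxy)phenyl]-3-{(2S,3R)-3-{[2,4-bis(methoxymethoxy)phenyl](hydroxy)methyl}-2-[4-(methoxymethoxy)phenyl]-2,3-dihydro-1-benzofuran-5-yl}prop-2-en-1-one (carbinol epimers), via aryllithium 18 (not isolated), via dilithium bis-adduct 19 (not isolated)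
Conditions: 17, n-BuLi (2.3 equiv), THF, −78 °C; add 15, −78 °C; AcOH quench at −78 °C
Reagents that add atoms: none
Why: Bromine–lithium exchange followed by aldehyde 1,2-addition and Weinreb ketone synthesis in one operation, in which the chelated tetrahedral adduct stops over-addition, the low temperature and acidic quench protect C3, and the new carbinol centre is removed in step 9 (the C3 descriptor changes to R only through ligand ranking).

**Step 9**
Reactants: 20 enone alcohol
Product: 21 pentakis(methoxymethyl) ether of the target, (2S,3S)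
Conditions: Dess–Martin periodinane, CH2Cl2, 0 °C → rt
Reagents that add atoms: none
Why: Dess–Martin oxidation turns the hindered benzylic alcohol into the aryl ketone under non-basic conditions, so the new β-aryloxy ketone cannot ring-open by E1cB and C2 and C3 stay trans and intact.

**Step 10**
Reactants: 21 pentakis(methoxymethyl) ether
Product: 22 target CNP0288976.2, (2E)-1-(2,4-dihydroxyphenyl)-3-[(2S,3S)-3-(2,4-dihydroxybenzoyl)-2-(4-hydroxyphenyl)-2,3-dihydro-1-benzofuran-5-yl]prop-2-en-1-one
Conditions: HCl (1.25 M in MeOH), MeOH/THF, 35 °C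
Reagents that add atoms: none
Why: Acid-catalysed transacetalisation to methanol removes all five aryl MOM groups under the mild conditions usual for 2'-hydroxychalcones, and any reversible C2–O ionisation recloses to the favoured trans isomer under control of the intact C3.

**Compound list**
1 | (R)-but-3-yn-2-ol | C[C@@H](O)C#C | starting material
2 | 4-bromophenol | Oc1ccc(Br)cc1 | starting material
3 | 1-bromo-4-{[(2S)-but-3-yn-2-yl]oxy}benzene | C[C@H](Oc1ccc(Br)cc1)C#C | intermediate
4 | 4-(methoxymethoxy)benzaldehyde | COCOc1ccc(C=O)cc1 | starting material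
5 | [(3S)-3-(4-bromophenoxy)but-1-yn-1-yl]lithium | C[C@H](Oc1ccc(Br)cc1)C#C[Li] | intermediate
6 | lithium (4S)-4-(4-bromophenoxy)-1-[4-(methoxymethoxy)phenyl]pent-2-yn-1-olate (C1 epimers) | [Li+].C[C@H](Oc1ccc(Br)cc1)C#CC([O-])c1ccc(OCOC)cc1 | intermediate
7 | TBS ether of (4S)-4-(4-bromophenoxy)-1-[4-(methoxymethoxy)phenyl]pent-2-yn-1-ol (C1 epimers) | C[C@H](Oc1ccc(Br)cc1)C#CC(O[Si](C)(C)C(C)(C)C)c1ccc(OCOC)cc1 | intermediate
8 | TBS ether of (2Z,4S)-4-(4-bromophenoxy)-1-[4-(methoxymethoxy)phenyl]pent-2-en-1-ol (C1 epimers) | C[C@H](Oc1ccc(Br)cc1)/C=C\C(O[Si](C)(C)C(C)(C)C)c1ccc(OCOC)cc1 | intermediate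
9 | 4-bromo-6-[(2S,3E)-1-(TBS-oxy)-1-[4-(methoxymethoxy)phenyl]pent-3-en-2-yl]cyclohexa-2,4-dien-1-one | O=C1C=CC(Br)=CC1[C@H](/C=C/C)C(O[Si](C)(C)C(C)(C)C)c1ccc(OCOC)cc1 | intermediate
10 | 4-bromo-2-[(2S,3E)-1-(TBS-oxy)-1-[4-(methoxymethoxy)phenyl]pent-3-en-2-yl]phenol | Oc1ccc(Br)cc1[C@H](/C=C/C)C(O[Si](C)(C)C(C)(C)C)c1ccc(OCOC)cc1 | intermediate
11 | (2S,3S)-5-bromo-2-[4-(methoxymethoxy)phenyl]-3-[(1E)-prop-1-en-1-yl]-2,3-dihydro-1-benzofuran | Brc1ccc2c(c1)[C@H](/C=C/C)[C@@H](c1ccc(OCOC)cc1)O2 | intermediate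
12 | N-methoxy-N-methylprop-2-enamide | C=CC(=O)N(C)OC | starting material
13 | (2E)-N-methoxy-N-methyl-3-{(2S,3S)-2-[4-(methoxymethoxy)phenyl]-3-[(1E)-prop-1-en-1-yl]-2,3-dihydro-1-benzofuran-5-yl}prop-2-enamide | O=C(/C=C/c1ccc2c(c1)[C@H](/C=C/C)[C@@H](c1ccc(OCOC)cc1)O2)N(C)OC | intermediate
14 | secondary ozonide of 13 (5-methyl-1,2,4-trioxolan-3-yl group at C3) | O=C(/C=C/c1ccc2c(c1)[C@H](C1OOC(C)O1)[C@@H](c1ccc(OCOC)cc1)O2)N(C)OC | intermediate
15 | (2E)-3-{(2S,3S)-3-formyl-2-[4-(methoxymethoxy)phenyl]-2,3-dihydro-1-benzofuran-5-yl}-N-methoxy-N-methylprop-2-enamide | O=C(/C=C/c1ccc2c(c1)[C@H](C=O)[C@@H](c1ccc(OCOC)cc1)O2)N(C)OC | intermediate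
16 | 4-bromobenzene-1,3-diol | Oc1ccc(Br)c(O)c1 | starting material
17 | 1-bromo-2,4-bis(methoxymethoxy)benzene | COCOc1ccc(Br)c(OCOC)c1 | intermediate
18 | [2,4-bis(methoxymethoxy)phenyl]lithium | [Li]c1ccc(OCOC)cc1OCOC | intermediate
19 | dilithium bis-adduct (C3 carbinolate plus Weinreb tetrahedral alkoxide) | [Li+].[Li+].[O-]C(/C=C/c1ccc2c(c1)[C@H](C([O-])c1ccc(OCOC)cc1OCOC)[C@@H](c1ccc(OCOC)cc1)O2)(N(C)OC)c1ccc(OCOC)cc1OCOC | intermediate
20 | (2S,3R) enone alcohol (carbinol epimers) | O=C(/C=C/c1ccc2c(c1)[C@H](C(O)c1ccc(OCOC)cc1OCOC)[C@@H](c1ccc(OCOC)cc1)O2)c1ccc(OCOC)cc1OCOC | intermediate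
21 | (2S,3S) pentakis(methoxymethyl) ether of the target | O=C(/C=C/c1ccc2c(c1)[C@H](C(=O)c1ccc(OCOC)cc1OCOC)[C@@H](c1ccc(OCOC)cc1)O2)c1ccc(OCOC)cc1OCOC | intermediate
22 | CNP0288976.2, (2S,3S), trans, E | O=C(/C=C/c1ccc2c(c1)[C@H](C(=O)c1ccc(O)cc1O)[C@@H](c1ccc(O)cc1)O2)c1ccc(O)cc1O | target

**Step count**
Total steps: 10.
Longest linear sequence: 9 (steps 1–6, 8, 9, 10).

**Steps most likely to fail**

Step 4. The bulky inside substituent of the Z-alkene may slow the [3,3] shift so much that loss of 4-bromophenol takes over.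
- The fallback sets out from 2 and 4 and switches both the carbinol configuration and the alkene geometry, which leads to the same C3 configuration.
- Mitsunobu coupling of 2 with (S)-but-3-yn-2-ol F1 gives 1-bromo-4-{[(2R)-but-3-yn-2-yl]oxy}benzene F2.
- Hydrozirconation with Cp2Zr(H)Cl, transmetalation with Me2Zn and addition to 4 give the (2E,4R)-allylic alcohol F3.
- TBSCl and imidazole give its silyl ether F4.
- The less crowded E-ether rearranges with Eu(fod)3 at 50–80 °C, and the route is rejoined at phenol 10.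
- The minor Z-propenyl isomer, which carries the opposite C3 configuration, is removed by chromatography.

Step 6. Ozone may also cut the electron-rich cinnamamide alkene.
- The fallback sets out from 11 and reverses the order of events.
- Ozonolysis of the only alkene in 11 gives (2S,3S)-5-bromo-2-[4-(methoxymethoxy)phenyl]-2,3-dihydro-1-benzofuran-3-carbaldehyde F5.
- One equivalent of aryllithium 18 gives the (2S,3R) bromo alcohol F6.
- Aryllithium 18 and 12 give 1-[2,4-bis(methoxymethoxy)phenyl]prop-2-en-1-one F7.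
- A Heck reaction of F6 with F7 (Pd(OAc)2, P(o-tol)3, NaOAc, DMA) is run while C3 still carries no carbonyl group, and the route is rejoined at 20.

Step 10. A Brønsted acid may open the C2–O bond of the freed p-hydroxybenzyl ether. Loss of the C3 proton would then cause racemisation, or the 2'-hydroxychalcone may cyclise to a flavanone.
- The fallback sets out from 21 and avoids protic acid by silyl transfer.
- TMSOTf and 2,2'-bipyridyl in MeCN at 0 °C exchange each aryl MOM ether for a silyl ether, giving the pentakis(trimethylsilyl) ether F8.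
- Water at pH 7 and rt hydrolyses F8, and the route is rejoined at 22.

**Further compounds**
F1 | step 4 | (S)-but-3-yn-2-ol (bought) | C[C@H](O)C#C
F2 | step 4 | 1-bromo-4-{[(2R)-but-3-yn-2-yl]oxy}benzene | C[C@@H](Oc1ccc(Br)cc1)C#C
F3 | step 4 | (2E,4R)-4-(4-bromophenoxy)-1-[4-(methoxymethoxy)phenyl]pent-2-en-1-ol (C1 epimers) | C[C@@H](Oc1ccc(Br)cc1)/C=C/C(O)c1ccc(OCOC)cc1
F4 | step 4 | TBS ether of F3 | C[C@@H](Oc1ccc(Br)cc1)/C=C/C(O[Si](C)(C)C(C)(C)C)c1ccc(OCOC)cc1
F5 | step 6 | (2S,3S)-5-bromo-2-[4-(methoxymethoxy)phenyl]-2,3-dihydro-1-benzofuran-3-carbaldehyde | Brc1ccc2c(c1)[C@H](C=O)[C@@H](c1ccc(OCOC)cc1)O2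
F6 | step 6 | [2,4-bis(methoxymethoxy)phenyl]{(2S,3R)-5-bromo-2-[4-(methoxymethoxy)phenyl]-2,3-dihydro-1-benzofuran-3-yl}methanol (carbinol epimers) | Brc1ccc2c(c1)[C@H](C(O)c1ccc(OCOC)cc1OCOC)[C@@H](c1ccc(OCOC)cc1)O2
F7 | step 6 | 1-[2,4-bis(methoxymethoxy)phenyl]prop-2-en-1-one | C=CC(=O)c1ccc(OCOC)cc1OCOC
F8 | step 10 | (2S,3S) pentakis(trimethylsilyl) ether of the target | O=C(/C=C/c1ccc2c(c1)[C@H](C(=O)c1ccc(O[Si](C)(C)C)cc1O[Si](C)(C)C)[C@@H](c1ccc(O[Si](C)(C)C)cc1)O2)c1ccc(O[Si](C)(C)C)cc1O[Si](C)(C)C
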